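**Plan**

- Numbering: furo[3,4-c]furan-1-one core C1(=O)–O2–C3(Ar)–C3a–C4H2–O5–C6(Ar′)–C6a, with C6a bonded to C1 and C3a; ring A = lactone, ring B = tetrahydrofuran.
- Retrosynthesis cuts, in order: the five O-benzyl groups; the C6–aryl bond (conjugate arylation of enol-ether lactone 13); the C4–O5 bond, which takes ring B back to a cyclopropane aldehyde (C4 re-bonded to C6a); the cyclopropane bonds C6a–C3a and C6a–C4 (carbene plus vinyl group); the ester C–O bond and the C3–vinyl bond.
- Forward order: C3 carbinol, ester, vinyl diazo ester, ring A and the cyclopropane in one carbene step, aldehyde, ring B by C4–O5 closure (as its 6,6a-dehydro form), aryl at C6, debenzylation.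
- Stereochemistry: C3 from lipase resolution of the vinyl carbinol; C3a from carbinol-directed cyclopropanation (aryl anti to the new CH2); C6 and C6a from convex-face aryl transfer and protonation to the only possible cis-fused bicycle.
- Enabling feature: O5 is carried by C6, C6 and the lactone carbonyl C1 both sit on C6a, and C4 hangs on the neighbouring C3a. Ring B is therefore the ring-expanded form of a cyclopropane C6a–C3a–C4 that bears two carbonyl groups on C6a, one of whose oxygens becomes O5.

Key step: step 7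

Remark: all five phenols are carried as benzyl ethers; compounds 1, 2 (THF solution), 6 and 14 are taken as commercial.

**Step 1**
Reactants: 1 3,4,5-tris(benzyloxy)benzaldehyde; 2 vinylmagnesium bromide
Product: 4 rac-1-[3,4,5-tris(benzyloxy)phenyl]prop-2-en-1-ol, via bromomagnesium alkoxide 3 (not isolated)
Conditions: THF, −78 → 0 °C; then aq. NH4Cl
Reagents that add atoms: none
Why: Grignard 1,2-addition to a non-enolisable aryl aldehyde is reliable; the carbinol centre (future C3) forms racemic and is resolved in step 2.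

**Step 2**
Reactants: 4 rac-1-[3,4,5-tris(benzyloxy)phenyl]prop-2-en-1-ol
Product: 5 (S)-1-[3,4,5-tris(benzyloxy)phenyl]prop-2-en-1-ol
Conditions: Novozym 435 (immobilised Candida antarctica lipase B), vinyl acetate, toluene, 30 °C, stopped just past half conversion; chromatography
Reagents that add atoms: none
Why: Lipase-catalysed kinetic resolution by irreversible transesterification; with aryl as the large and vinyl as the small carbinol substituent the enzyme should acylate the (R)-enantiomer and leave the (S)-alcohol 5, which fixes C3.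

**Step 3**
Reactants: 5 (S)-1-[3,4,5-tris(benzyloxy)phenyl]prop-2-en-1-ol; 6 (E)-4-phenylbut-3-enoic acid
Product: 7 (S)-1-[3,4,5-tris(benzyloxy)phenyl]prop-2-en-1-yl (E)-4-phenylbut-3-enoate
Conditions: DCC, DMAP (cat.), CH2Cl2, 0 °C → rt
Reagents that add atoms: none
Why: Steglich esterification acylates at oxygen, so the carbinol C–O bond and its (S) configuration are untouched, and the mild conditions should leave the styrene-conjugated β,γ-alkene in place.

**Step 4**
Reactants: 7 (S)-1-[3,4,5-tris(benzyloxy)phenyl]prop-2-en-1-yl (E)-4-phenylbut-3-enoate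
Product: 8 (S)-1-[3,4,5-tris(benzyloxy)phenyl]prop-2-en-1-yl (E)-2-diazo-4-phenylbut-3-enoate
Conditions: p-ABSA, DBU, MeCN, 0 °C; used at once
Reagents that add atoms: 4-acetamidobenzenesulfonyl azide (p-ABSA), CC(=O)Nc1ccc(cc1)S(=O)(=O)N=[N+]=[N-]
Why: Regitz diazo transfer to the methylene activated by both the ester and the styryl group gives the vinyl diazo ester; low temperature and prompt use should limit its electrocyclisation to a pyrazole.

**Step 5**
Reactants: 8 (S)-1-[3,4,5-tris(benzyloxy)phenyl]prop-2-en-1-yl (E)-2-diazo-4-phenylbut-3-enoate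
Product: 9 (1S,4S,5S)-1-[(E)-2-phenylethenyl]-4-[3,4,5-tris(benzyloxy)phenyl]-3-oxabicyclo[3.1.0]hexan-2-one
Conditions: Rh2(OAc)4 (1 mol%), CH2Cl2, rt, slow addition of 8
Reagents that add atoms: none
Why: Intramolecular cyclopropanation of the tethered terminal alkene by the rhodium vinylcarbene forms ring A and the necessarily cis-fused cyclopropane together; the carbinol centre should steer the carbene to the alkene face that keeps the allylic C–H eclipsed with the alkene and the aryl group anti to the new CH2, which sets C5 (future C3a) and C1, the minor syn isomer being removed by chromatography.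

**Step 6**
Reactants: 9 (1S,4S,5S)-1-[(E)-2-phenylethenyl]-4-[3,4,5-tris(benzyloxy)phenyl]-3-oxabicyclo[3.1.0]hexan-2-one
Product: 11 (1R,4S,5S)-2-oxo-4-[3,4,5-tris(benzyloxy)phenyl]-3-oxabicyclo[3.1.0]hexane-1-carbaldehyde, via secondary ozonide 10 (not isolated)
Conditions: O3, CH2Cl2, −78 °C, to the alkene end-point; then Me2S, −78 °C → rt
Reagents that add atoms: ozone, [O-][O+]=O
Why: Ozonolysis with reductive work-up cleaves the styryl C=C, which should react with ozone far faster than the alkoxy-arenes at −78 °C, and unmasks the formyl group on the quaternary cyclopropane carbon without touching a stereocentre.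

**Step 7**
Reactants: 11 (1R,4S,5S)-2-oxo-4-[3,4,5-tris(benzyloxy)phenyl]-3-oxabicyclo[3.1.0]hexane-1-carbaldehyde
Product: 13 (3S,3aR)-3-[3,4,5-tris(benzyloxy)phenyl]-3a,4-dihydro-1H,3H-furo[3,4-c]furan-1-one, via ring-opened iodomethyl enolate 12 (not isolated)
Conditions: n-Bu4NI (20 mol%), MeCN, 70 °C
Reagents that add atoms: none
Why: Iodide opens the doubly acceptor-activated cyclopropane by SN2 attack at its unsubstituted methylene (future C4), breaking the C4–C6a bond to give the 2-formyl-lactone enolate 12, whose formyl oxygen then displaces iodide from the same carbon, so that the net change is a Cloke–Wilson acylcyclopropane-to-dihydrofuran rearrangement that forms C4–O5. The closest known reaction type is the halide- or Lewis-base-catalysed Cloke–Wilson ring expansion of 1-acylcyclopropane-1-carboxylic esters to 4,5-dihydrofuran-3-carboxylates. Ring B closes in a 5-exo-tet O-alkylation, whereas re-closure through carbon (3-exo-tet) only returns 11, so the equilibrium should drain to the less strained bicyclo[3.3.0] enol ether 13. No stereocentre is created: C3 and C3a are retained because none of their bonds is broken, and the C6a centre is erased on purpose and set again in step 8. The step needs attack at the methylene in preference to the ring-fusion methine and the benzylic lactone carbon C3, which is secured by the primary, unhindered carbon and by the lactone carbonyl, which is locked so that its π* orbital overlaps the C4–C6a bond and not the in-plane C3a–C6a bond. It also needs closure through the formyl and not the lactone oxygen, which is secured by geometry (the latter would give a bridgehead ketene acetal) and by the non-chelating ammonium counter-ion, which leaves the enolate free to turn its formyl oxygen towards C4.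

**Step 8**
Reactants: 13 (3S,3aR)-3-[3,4,5-tris(benzyloxy)phenyl]-3a,4-dihydro-1H,3H-furo[3,4-c]furan-1-one; 14 3,4-bis(benzyloxy)phenylboronic acid
Product: 15 (3S,3aR,6S,6aS)-6-[3,4-bis(benzyloxy)phenyl]-3-[3,4,5-tris(benzyloxy)phenyl]tetrahydro-1H,3H-furo[3,4-c]furan-1-one
Conditions: [Rh(OH)(cod)]2 (3 mol%), 14 (2 equiv), dioxane/H2O (10:1), 60 °C
Reagents that add atoms: none
Why: Rhodium-catalysed conjugate addition of an arylboronic acid (Hayashi–Miyaura reaction) to the ring-held β-alkoxy-α,β-unsaturated lactone; syn aryl-rhodation of C6=C6a can take place only on the convex face (the face of H-3a), because rhodium on the other face of C6a would impose a trans ring fusion, so the aryl group should enter C6 exo (6S), and protonation of the rhodium enolate at C6a from the same face gives the cis-fused lactone (6aS), while the in-ring C6–O5 bond lies near the nodal plane of the enolate and so resists β-alkoxide elimination.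

**Step 9**
Reactants: 15 (3S,3aR,6S,6aS)-6-[3,4-bis(benzyloxy)phenyl]-3-[3,4,5-tris(benzyloxy)phenyl]tetrahydro-1H,3H-furo[3,4-c]furan-1-one
Product: 16 (3S,3aR,6S,6aS)-6-(3,4-dihydroxyphenyl)-3-(3,4,5-trihydroxyphenyl)tetrahydro-1H,3H-furo[3,4-c]furan-1-one
Conditions: H2 (1 atm), 10% Pd/C, EtOAc/MeOH, rt, stopped at complete O-debenzylation; work-up under argon
Reagents that add atoms: none
Why: Catalytic hydrogenolysis removes the five aryl benzyl ethers under neutral conditions at ambient pressure; ArO–CH2Ph bonds should cleave much faster than the benzylic lactone C3–O2 and benzylic ether C6–O5 bonds, and no stereocentre is involved.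

**Compound list**

1 | 3,4,5-tris(benzyloxy)benzaldehyde | O=Cc1cc(OCc2ccccc2)c(OCc2ccccc2)c(OCc2ccccc2)c1 | starting material
2 | vinylmagnesium bromide | C=C[Mg]Br | starting material
3 | bromomagnesium 1-[3,4,5-tris(benzyloxy)phenyl]prop-2-en-1-olate (racemic, not isolated) | C=CC(O[Mg]Br)c1cc(OCc2ccccc2)c(OCc2ccccc2)c(OCc2ccccc2)c1 | intermediate
4 | rac-1-[3,4,5-tris(benzyloxy)phenyl]prop-2-en-1-ol | C=CC(O)c1cc(OCc2ccccc2)c(OCc2ccccc2)c(OCc2ccccc2)c1 | intermediate
5 | (S)-1-[3,4,5-tris(benzyloxy)phenyl]prop-2-en-1-ol | C=C[C@H](O)c1cc(OCc2ccccc2)c(OCc2ccccc2)c(OCc2ccccc2)c1 | intermediate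
6 | (E)-4-phenylbut-3-enoic acid | OC(=O)C/C=C/c1ccccc1 | starting material
7 | (S)-1-[3,4,5-tris(benzyloxy)phenyl]prop-2-en-1-yl (E)-4-phenylbut-3-enoate | C=C[C@H](OC(=O)C/C=C/c1ccccc1)c1cc(OCc2ccccc2)c(OCc2ccccc2)c(OCc2ccccc2)c1 | intermediate
8 | (S)-1-[3,4,5-tris(benzyloxy)phenyl]prop-2-en-1-yl (E)-2-diazo-4-phenylbut-3-enoate | C=C[C@H](OC(=O)C(=[N+]=[N-])/C=C/c1ccccc1)c1cc(OCc2ccccc2)c(OCc2ccccc2)c(OCc2ccccc2)c1 | intermediate
9 | (1S,4S,5S)-1-[(E)-2-phenylethenyl]-4-[3,4,5-tris(benzyloxy)phenyl]-3-oxabicyclo[3.1.0]hexan-2-one (aryl anti to the cyclopropane CH2) | c1ccccc1/C=C/[C@@]12C[C@@H]1[C@@H](c1cc(OCc3ccccc3)c(OCc3ccccc3)c(OCc3ccccc3)c1)OC2=O | intermediate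
10 | secondary ozonide of 9 (3-phenyl-1,2,4-trioxolan-5-yl in place of the styryl group; trioxolane centres unspecified; not isolated) | c1ccccc1C1OOC(O1)[C@@]12C[C@@H]1[C@@H](c1cc(OCc3ccccc3)c(OCc3ccccc3)c(OCc3ccccc3)c1)OC2=O | intermediate
11 | (1R,4S,5S)-2-oxo-4-[3,4,5-tris(benzyloxy)phenyl]-3-oxabicyclo[3.1.0]hexane-1-carbaldehyde | O=C[C@@]12C[C@@H]1[C@@H](c1cc(OCc3ccccc3)c(OCc3ccccc3)c(OCc3ccccc3)c1)OC2=O | intermediate
12 | tetrabutylammonium enolate of (4S,5S)-4-(iodomethyl)-2-oxo-5-[3,4,5-tris(benzyloxy)phenyl]oxolane-3-carbaldehyde (not isolated) | CCCC[N+](CCCC)(CCCC)CCCC.[O-]C=C1C(=O)O[C@H](c2cc(OCc3ccccc3)c(OCc3ccccc3)c(OCc3ccccc3)c2)[C@H]1CI | intermediate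
13 | (3S,3aR)-3-[3,4,5-tris(benzyloxy)phenyl]-3a,4-dihydro-1H,3H-furo[3,4-c]furan-1-one | O=C1O[C@H](c2cc(OCc3ccccc3)c(OCc3ccccc3)c(OCc3ccccc3)c2)[C@H]2COC=C12 | intermediate
14 | 3,4-bis(benzyloxy)phenylboronic acid | OB(O)c1ccc(OCc2ccccc2)c(OCc2ccccc2)c1 | starting material
15 | (3S,3aR,6S,6aS)-6-[3,4-bis(benzyloxy)phenyl]-3-[3,4,5-tris(benzyloxy)phenyl]tetrahydro-1H,3H-furo[3,4-c]furan-1-one | O=C1O[C@H](c2cc(OCc3ccccc3)c(OCc3ccccc3)c(OCc3ccccc3)c2)[C@H]2CO[C@H](c3ccc(OCc4ccccc4)c(OCc4ccccc4)c3)[C@@H]12 | intermediate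
16 | (3S,3aR,6S,6aS)-6-(3,4-dihydroxyphenyl)-3-(3,4,5-trihydroxyphenyl)tetrahydro-1H,3H-furo[3,4-c]furan-1-one | O=C1O[C@H](c2cc(O)c(O)c(O)c2)[C@H]2CO[C@H](c3ccc(O)c(O)c3)[C@@H]12 | target

**Summary**

Total step count: 9. Longest linear sequence: 9 steps (1 to 16).

The three steps most likely to fail:

Step 8. The donor-substituted, α-branched enoate may be too unreactive towards aryl-rhodium insertion, so that protodeboronation of 14 outruns the addition. The fallback sets out from 13 and replaces the catalytic rhodium cycle by a silyl-activated organocopper addition in an aprotic medium. [3,4-Bis(benzyloxy)phenyl]magnesium bromide F1 is made from commercial 4-bromo-1,2-bis(benzyloxy)benzene and magnesium in THF. It is added to 13 with CuBr·SMe2 (10 mol%) and Me3SiCl in THF at −78 °C, which should deliver the aryl group to the convex face of C6 and trap the enolate as the trimethylsilyl ketene acetal of 15 F2. Mild aqueous acid then protonates C6a from the convex face and the route is rejoined at 15.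

Step 7. Ring opening by a non-activated iodide may be too slow for the catalytic rearrangement to turn over. The fallback sets out from 11 and separates opening and closure. Stoichiometric MgI2 in THF (0 °C to rt) opens the chelated formyl lactone at the methylene, and aqueous work-up gives (4S,5S)-3-(hydroxymethylidene)-4-(iodomethyl)-5-[3,4,5-tris(benzyloxy)phenyl]oxolan-2-one F3. Ag2CO3 in CH2Cl2 at rt then removes iodide and closes the same C4–O5 bond through the enol oxygen, rejoining the route at 13.

Step 5. The carbinol centre may give only a weak facial bias with a terminal alkene, and carbene dimerisation may compete because the ester must reach its less stable s-cis conformer. The fallback sets out from 5 and builds the same ring system by an oxidative radical cyclisation.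
- Steglich esterification of 5 with mono-tert-butyl malonate gives tert-butyl (S)-1-[3,4,5-tris(benzyloxy)phenyl]prop-2-en-1-yl malonate F4.
- Mn(OAc)3·2H2O and Cu(OAc)2·H2O in AcOH at 50–60 °C should effect 5-exo cyclisation of the malonyl radical through a chair-like transition state with the aryl group pseudo-equatorial, followed by copper-mediated three-ring closure, giving tert-butyl (1S,4S,5S)-2-oxo-4-[3,4,5-tris(benzyloxy)phenyl]-3-oxabicyclo[3.1.0]hexane-1-carboxylate F5 with the aryl anti.
- CF3CO2H in CH2Cl2 gives (1R,4S,5S)-2-oxo-4-[3,4,5-tris(benzyloxy)phenyl]-3-oxabicyclo[3.1.0]hexane-1-carboxylic acid F6.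
- BH3·SMe2 in THF reduces the acid in preference to the lactone to (1R,4S,5S)-1-(hydroxymethyl)-4-[3,4,5-tris(benzyloxy)phenyl]-3-oxabicyclo[3.1.0]hexan-2-one F7.
- Dess–Martin periodinane oxidises F7 to the aldehyde, rejoining the route at 11.

**Further compounds**

F1 | step 8 | [3,4-bis(benzyloxy)phenyl]magnesium bromide | Br[Mg]c1ccc(OCc2ccccc2)c(OCc2ccccc2)c1
F2 | step 8 | trimethylsilyl ketene acetal of 15 (O-silylated at C1, C1=C6a, configuration at C3, C3a and C6 as in 15) | C[Si](C)(C)OC1=C2[C@@H](c3ccc(OCc4ccccc4)c(OCc4ccccc4)c3)OC[C@@H]2[C@@H](c2cc(OCc3ccccc3)c(OCc3ccccc3)c(OCc3ccccc3)c2)O1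
F3 | step 7 | (4S,5S)-3-(hydroxymethylidene)-4-(iodomethyl)-5-[3,4,5-tris(benzyloxy)phenyl]oxolan-2-one | OC=C1C(=O)O[C@H](c2cc(OCc3ccccc3)c(OCc3ccccc3)c(OCc3ccccc3)c2)[C@H]1CI
F4 | step 5 | tert-butyl (S)-1-[3,4,5-tris(benzyloxy)phenyl]prop-2-en-1-yl malonate | C=C[C@H](OC(=O)CC(=O)OC(C)(C)C)c1cc(OCc2ccccc2)c(OCc2ccccc2)c(OCc2ccccc2)c1
F5 | step 5 | tert-butyl (1S,4S,5S)-2-oxo-4-[3,4,5-tris(benzyloxy)phenyl]-3-oxabicyclo[3.1.0]hexane-1-carboxylate | CC(C)(C)OC(=O)[C@@]12C[C@@H]1[C@@H](c1cc(OCc3ccccc3)c(OCc3ccccc3)c(OCc3ccccc3)c1)OC2=O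
F6 | step 5 | (1R,4S,5S)-2-oxo-4-[3,4,5-tris(benzyloxy)phenyl]-3-oxabicyclo[3.1.0]hexane-1-carboxylic acid | OC(=O)[C@@]12C[C@@H]1[C@@H](c1cc(OCc3ccccc3)c(OCc3ccccc3)c(OCc3ccccc3)c1)OC2=O
F7 | step 5 | (1R,4S,5S)-1-(hydroxymethyl)-4-[3,4,5-tris(benzyloxy)phenyl]-3-oxabicyclo[3.1.0]hexan-2-one | OC[C@@]12C[C@@H]1[C@@H](c1cc(OCc3ccccc3)c(OCc3ccccc3)c(OCc3ccccc3)c1)OC2=O
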